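## Structural features

The target is a 3-substituted 8-hydroxy-6-methoxyisocoumarin: ring A is the resorcinol-type benzene (C4a to C8a) and ring B the pyranone (C1, O2, C3, C4). A single exocyclic CH2 joins C3 to C5' of a γ-butyrolactone, ring C. Ring C holds the only two stereocentres: C3' (S), a secondary alcohol alpha to the lactone carbonyl, and the fully substituted C5' (R), which bears the ring oxygen, CHCl2, the ring CH2 and the CH2 link. They stand 1,3 to each other across C4'H2, with the hydroxyl and CHCl2 cis and the hydroxyl trans to the CH2 link. The fragile groups are the α-hydroxy lactone (epimerizable at C3', opened by nucleophilic base), the CHCl2 group (reducing metals, strong base), the enol lactone of ring B and the chelated C8 phenol. The real difficulty is C5': an oxygenated quaternary carbon whose only neighbouring stereocentre is two bonds away, so 1,3-induction is weak, and which must be tied to the arene without strong base. Ring A is a 1,3-dioxygenated benzene whose adjacent carbon substituents (C1 on C8a, C4 on C4a) sit exactly where an oxygenated butadiene (C5 to C8) places them on adding across an alkynoate (C4a, C8a, carboxyl C1). The key step uses this: ring A is built by cycloaddition onto a diynoate that already contains ring C, and the spare triple bond becomes C3–C4, onto which ring B closes from the C1 ester oxygen.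

## Logic of the disconnections

20 to 19. The O2–C3 bond of ring B is cut, so C3–C4 becomes a triple bond and C1 a methyl ester. The ester oxygen and the alkyne are ortho neighbours on ring A, and joining them is an isomerization with loss of one methyl group. This removes ring B and leaves no protecting group to take off afterwards. The forward step must close 6-endo and not 5-exo, and must spare both lactones, CHCl2 and two free hydroxyls.

19 to 13 and 15. The C5–C4a and C8–C8a bonds are cut, which removes ring A entirely: C5 to C8 with both oxygens go to 15, while C4a and C8a become the ester-bearing triple bond of 13. The substitution pattern of ring A is the regiochemical signature of this diene–ynoate pairing, so no benzene has to be bought, halogenated or coupled. The gain is ring A with OH, OMe, C1 and C4 correctly placed in one operation, on a fragment that already holds both stereocentres. The forward step must pick the ester-conjugated triple bond in the right orientation, leave the second triple bond and the lactone intact on heating, and not lose diene to the free hydroxyl. The last demand is met by silylating 13 in the flask to 16 before 15 is added, so no separate protection or deprotection step is needed.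

13 to 10 and 12. The sp–sp bond between the two triple bonds is cut. This separates a three-carbon ester unit, one step from 11, from the chiral lactone, which keeps a terminal alkyne. The forward heterocoupling needs a base too hindered to open the lactone or isomerize the skipped diyne.

10 to 6 and 7. The bond from C5' to the propargylic CH2 and the acyl–oxygen bond of ring C are cut. This gives a dichloromethyl ketone whose alcohol and carboxyl are held together in a dioxolanone, which serves as protecting group and as the acyl donor that closes ring C. The quaternary carbon is thus made early, on cheap material. The forward step would need facial selectivity under 1,3-induction from C3', which cannot be relied on, so it is planned as an addition giving both C5' epimers followed by separation. It also needs an organometallic that does not reduce C–Cl bonds.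

6 to 4 to 2. Both C–Cl bonds are cut back to a sulfoxonium ylide carbon, then the bond between that carbon and the ketone carbon. The reason is safety: an acid is homologated to a dichloromethyl ketone without diazomethane and without an organolithium next to the epimerizable C3'. The forward steps must deliver exactly two chlorines, one as electrophile and one as nucleophile.

2 to 1, 15 to 14, 12 to 11. The acetonide is cut to 1, where one step differentiates the two carboxyls, protects the alcohol and brings C3' from the chiral pool. The O–Si bond of 15 is cut to 14 and the C–Br bond of 12 to 11. Each is one functional-group step on a purchased compound.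

## Other disconnections considered

Alternative 1: The cut falls on C4a–C4 and C8a–C1, so ring A is bought as a 3,5-dimethoxybenzene and both carbon substituents are attached at once. Forward, the iodo triflate A2 would be treated with an alkyllithium at low temperature, and the aryne released would add the ketene acetal A3 by [2+2] cycloaddition to give the benzocyclobutenone acetal A1. The methoxy group beside the aryne bond steers the nucleophilic CH2 terminus to the remote aryne carbon, so the acetal carbon (future C1) ends next to the oxygenated C8 position.
- In its favour: the regiochemistry rests on a well-understood inductive effect; A1 is small, achiral and made before anything valuable is at stake; ring A oxygenation comes from a cheap phenol.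
- Against it here: A1 is far from the target. It would have to be hydrolysed to the ketone A4, opened to a benzylic anion and acylated by a lactone acetic acid derivative, which is carbanion chemistry exactly where the α-oxygenated lactone and CHCl2 are least tolerant. C8 arrives as a methyl ether needing selective demethylation, and a cryogenic organolithium and a strained intermediate are required.
- Comparison: it equals the chosen plan in forming both ring A carbon bonds in one cycloaddition. It is better in that its regiochemistry does not depend on telling two triple bonds apart. Mechanistically the chosen plan is gentler once the stereocentres are present. In step economy the chosen plan is shorter, because the four-membered ring is a detour (hydrolysis, opening and acylation, ring B closure, demethylation).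

Alternative 2: The cut is the O1'–C5' bond of ring C together with one C–Cl bond. Forward, the chlorovinyl hydroxy acid A6 would be treated with a chlorenium donor and a cinchona-derived catalyst, so that the carboxylate closes onto the disubstituted alkene carbon while chlorine adds to the chlorinated terminus, giving the lactone A5.
- In its favour: C5' is set by catalyst control and not by separation; the CHCl2 group and ring C are completed together under mild, non-basic conditions; desilylation of A5 would give 10, so the idea can be grafted onto the chosen route.
- Against it here: enantioface selection in such chlorolactonizations is most dependable for aryl-substituted alkenoic acids, whereas A6 has two alkyl-type groups of similar size on the alkene and a deactivating vinylic chlorine. The resident C3' hydroxyl makes one catalyst antipode mismatched and may compete as a nucleophile. A6 is itself a multistep target with a defined α-hydroxy acid.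
- Comparison: on control of C5' this alternative is the better of the two. Mechanistically the two are equally mild. On step economy the chosen plan should reach 10 in four steps from 1, which A6 alone is unlikely to match. The alternative says nothing about rings A and B, so it replaces only the early part.

Alternative 3: The cut is O2–C3 and C3=C4 of ring B. Forward, the carboxylate of the phosphonium salt A8 would be acylated by the acid chloride A9, and the ylide formed with a tertiary amine would olefinate the new anhydride carbonyl intramolecularly to give the 6,8-dimethoxyisocoumarin A7.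
- In its favour: ring B forms without metals and with no 5-exo versus 6-endo question; the plan is convergent; ring A is bought; no diynoate is handled.
- Against it here: in A9 the ring C oxygen is beta to the acyl chloride, so amine-induced ketene formation or elimination with opening of ring C threatens. C8 arrives methylated, so a selective demethylation and a separate desilylation follow. A9 needs a two-carbon acid chain on C5', made by the same uncontrolled ketone addition plus oxidation-state changes.
- Comparison: it equals the chosen plan in convergence. It is better in the certainty of ring B regiochemistry and in the stability of its intermediates. It is poorer in protecting-group economy (two deprotections at the end against none) and is expected to be equal or longer in step count.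

Key step: step 8

Remarks on the chemistry (assumptions):
- The quaternary ring C carbon keeps one spatial arrangement from 10 to 20. Its descriptor is S while the side chain is an alkyne (9, 10, 13, 16 to 19), because the ring CH2 outranks the propargylic CH2, and R in 20, where the isocoumarinylmethyl CH2 outranks the ring CH2.
- The C3' hydroxyl is carried free and is masked as a trimethylsilyl ether only inside the key step; this replaces a persistent silyl ether and saves a protection and a deprotection step.
- 14 is taken as purchased (otherwise one acid-catalysed step from methyl acetoacetate and trimethyl orthoformate). The ketene acetal geometry of 15 is immaterial, since that carbon becomes C8 of the arene.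
- Safety choices: no diazomethane, 7 handled as its toluene solution, 12 kept in solution, no organolithium on any chiral intermediate.

## Route

Step 1
Reactants: 1 (S)-malic acid
Product: 2 2-[(4S)-2,2-dimethyl-5-oxo-1,3-dioxolan-4-yl]acetic acid
Conditions: 2,2-dimethoxypropane, p-TsOH·H2O (cat.), rt; crystallization
Reagents that add atoms: 2,2-dimethoxypropane, COC(C)(C)OC
Why: Acid-catalysed transacetalization closes the α-hydroxy acid unit to the five-membered dioxolanone in preference to the six-membered alternative, which differentiates the two carboxyls and protects the alcohol in one operation; the stereocentre is not involved, so the S configuration of 1 is carried over.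

Step 2
Reactants: 2 2-[(4S)-2,2-dimethyl-5-oxo-1,3-dioxolan-4-yl]acetic acid
Product: 4 (5S)-5-[3-(dimethyloxo-λ6-sulfanylidene)-2-oxopropyl]-2,2-dimethyl-1,3-dioxolan-4-one, via acid chloride 3 (not isolated)
Conditions: (COCl)2, DMF (cat.), CH2Cl2, 0 °C to rt, evaporate; then Me3S(O)I/NaH (2.2 equiv, ylide preformed in THF at reflux), THF, 0 °C
Reagents that add atoms: trimethylsulfoxonium iodide, C[S+](C)(C)=O.[I-]
Why: Acid chloride formation is followed by C-acylation of the Corey–Chaykovsky ylide, and a second equivalent of ylide deprotonates the acylsulfoxonium salt to the stabilized keto ylide, a diazomethane-free one-carbon homologation. The acid chloride is far more electrophilic than the dioxolanone carbonyl and the ylide is too weak a base to epimerize the ring C–H.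

Step 3
Reactants: 4 (5S)-5-[3-(dimethyloxo-λ6-sulfanylidene)-2-oxopropyl]-2,2-dimethyl-1,3-dioxolan-4-one
Product: 6 (5S)-5-(3,3-dichloro-2-oxopropyl)-2,2-dimethyl-1,3-dioxolan-4-one, via chloro ylide 5 (not isolated)
Conditions: NCS (1.05 equiv), CH2Cl2, −20 °C; then HCl (4 M in dioxane, 1.5 equiv), 0 °C to rt
Reagents that add atoms: N-chlorosuccinimide, O=C1CCC(=O)N1Cl; hydrogen chloride, Cl
Why: Geminal dihalogenation of a keto sulfoxonium ylide: electrophilic chlorination of the nucleophilic ylide carbon gives 5, then HCl protonates that carbon and chloride displaces dimethyl sulfoxide by SN2 alpha to the ketone, the same substitution that converts such ylides into chloromethyl ketones. One chlorine enters as electrophile and one as nucleophile, which limits over-chlorination, and anhydrous acid leaves the acetonide intact.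

Step 4
Reactants: 6 (5S)-5-(3,3-dichloro-2-oxopropyl)-2,2-dimethyl-1,3-dioxolan-4-one; 7 propargyl bromide
Product: 10 (3S,5S)-5-(dichloromethyl)-3-hydroxy-5-(prop-2-yn-1-yl)oxolan-2-one, via allenylzinc bromide 8 (not isolated), via tertiary alcohol 9 (not isolated)
Conditions: 7 (80% in toluene), Zn dust, THF, 0 °C, solution decanted from the metal; 6, THF, −78 to 0 °C; 1 M HCl, rt; chromatography (C5 epimer removed)
Reagents that add atoms: none
Why: Barbier-type propargylation: 8 adds to the activated ketone through a cyclic SE2' transition state to give the homopropargylic alkoxide, and on acidification the tertiary alcohol 9 is acylated by the dioxolanone carbonyl (5-exo-trig) with loss of acetone, so ring C and the free C3 hydroxyl appear together. Preforming 8 and removing the metal keeps zinc away from the reducible C–Cl bonds. C3 comes from 1, while the new C5 forms under weak 1,3-induction only, so both epimers are expected and the 5S isomer (CHCl2 cis to OH, to be confirmed by NOE) is secured by chromatographic separation and not by control.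

Step 5
Reactants: 11 methyl propiolate
Product: 12 methyl 3-bromoprop-2-ynoate
Conditions: NBS (1.1 equiv), AgNO3 (10 mol %), acetone, rt; filtered and kept as a solution (lachrymator, not distilled)
Reagents that add atoms: N-bromosuccinimide, O=C1CCC(=O)N1Br
Why: Silver-catalysed electrophilic bromination of a terminal alkyne via the silver acetylide, a standard preparation of 1-bromoalkynes that leaves the ynoate untouched.

Step 6
Reactants: 10 (3S,5S)-5-(dichloromethyl)-3-hydroxy-5-(prop-2-yn-1-yl)oxolan-2-one; 12 methyl 3-bromoprop-2-ynoate
Product: 13 methyl 6-[(2S,4S)-2-(dichloromethyl)-4-hydroxy-5-oxooxolan-2-yl]hexa-2,4-diynoate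
Conditions: CuI (10 mol %), PdCl2(PPh3)2 (3 mol %), i-Pr2NH (2 equiv), THF, 0 °C, slow addition of 12 (1.3 equiv)
Reagents that add atoms: none
Why: Cadiot–Chodkiewicz-type heterocoupling in its Pd/Cu co-catalysed form: the copper acetylide of 10 is transferred to the alkynylpalladium bromide formed from 12 and reductive elimination gives the unsymmetrical diyne. A hindered secondary amine, low temperature and slow addition are chosen so that the lactone is not opened, the bromoynoate is not consumed by conjugate addition and homocoupling is limited; no stereocentre is touched.

Step 7
Reactants: 14 methyl (2E)-3-methoxybut-2-enoate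
Product: 15 (1Z)-1,3-dimethoxy-1-(trimethylsilyloxy)buta-1,3-diene
Conditions: LiN(i-Pr)2 (LDA), THF, −78 °C; Me3SiCl, −78 °C to rt; distillation
Reagents that add atoms: chlorotrimethylsilane, C[Si](C)(C)Cl
Why: Kinetic γ-deprotonation of the β-methoxy enoate gives the extended lithium dienolate, which is silylated on oxygen to the ketene acetal diene, the standard preparation of 1-alkoxy-1-silyloxy dienes.

Step 8
Reactants: 13 methyl 6-[(2S,4S)-2-(dichloromethyl)-4-hydroxy-5-oxooxolan-2-yl]hexa-2,4-diynoate; 15 (1Z)-1,3-dimethoxy-1-(trimethylsilyloxy)buta-1,3-diene
Product: 19 methyl 2-{3-[(2S,4S)-2-(dichloromethyl)-4-hydroxy-5-oxooxolan-2-yl]prop-1-yn-1-yl}-6-hydroxy-4-methoxybenzoate, via trimethylsilyl ether 16 (not isolated), via cycloadduct 17 (not isolated), via bis-silyl arene 18 (not isolated)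
Conditions: N,O-bis(trimethylsilyl)acetamide (BSA, 1.1 equiv), toluene, rt; then 15 (2 equiv), 80 °C; then 1 M HCl, THF, rt
Reagents that add atoms: none
Why: The electron-rich ketene acetal diene 15 and the ester-conjugated triple bond C2≡C3 of 16 combine in a normal-demand Diels–Alder reaction, the closest known type being the benzannulation of 1-alkoxy-1-silyloxy-3-alkoxybutadienes with alkynoates to 6-substituted 4-methoxysalicylates. Bond formation is concerted but asynchronous: the CH2 terminus of 15, which has the largest HOMO coefficient, bonds first to C3 of the diynoate (future C4a) and the acetal carbon then bonds to C2 (future C8a), which places the hydroxyl ortho and the methoxy para to the ester. Ring A is thereby closed by a suprafacial [4+2] cycloaddition of four diene carbons and two alkyne carbons, giving the 1,4-cyclohexadiene 17. 17 aromatizes by 1,4-elimination of methanol from the mixed acetal carbon and the doubly allylic CH2 to give 18, and dilute acid then removes both trimethylsilyl groups, leaving the phenol hydrogen-bonded to the ester. No lasting stereocentre is created, since the acetal carbon of 17 is destroyed on aromatization, and C3' and C5' are remote from the reacting π system. Site selectivity between the two triple bonds is secured by the ester, which is conjugated directly only with C2≡C3, whereas addition across C4≡C5 would put no acceptor on the carbon receiving the acetal terminus and C5 is shielded by the neopentyl-like CH2–C5' unit. Chemoselectivity towards the hydroxyl is secured by silylating it with BSA first, so that the diene is not consumed by protonation, while the lactone carbonyl and CHCl2 are inert to the neutral diene.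

Step 9
Reactants: 19 methyl 2-{3-[(2S,4S)-2-(dichloromethyl)-4-hydroxy-5-oxooxolan-2-yl]prop-1-yn-1-yl}-6-hydroxy-4-methoxybenzoate
Product: 20 (3S,5R)-5-(dichloromethyl)-3-hydroxy-5-[(8-hydroxy-6-methoxy-1-oxo-1H-isochromen-3-yl)methyl]oxolan-2-one
Conditions: AuCl3 (5 mol %), MeCN, H2O (5 equiv), 50 °C
Reagents that add atoms: water, O (it adds at C1 of the cyclized cation and ends as the C1 carbonyl oxygen, while the ester methoxy leaves as methanol)
Why: Trivalent gold activates the triple bond and the ester carbonyl oxygen attacks the alkyne carbon remote from the ring in a 6-endo-dig closure, a known isocoumarin synthesis from methyl 2-alkynylbenzoates; water adds to the resulting 1-methoxyisochromenylium ion at C1, methanol is lost and protodeauration gives C4–H. The C3' hydroxyl is trans to the alkynyl methylene on ring C and cannot reach the alkyne, and no stereocentre is involved; only the descriptor at C5' changes, because the side chain now outranks the ring CH2.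

## Compound list

1 | (S)-malic acid, (2S)-2-hydroxybutanedioic acid | OC(=O)C[C@H](O)C(=O)O | starting material
2 | 2-[(4S)-2,2-dimethyl-5-oxo-1,3-dioxolan-4-yl]acetic acid | OC(=O)C[C@@H]1OC(C)(C)OC1=O | intermediate
3 | 2-[(4S)-2,2-dimethyl-5-oxo-1,3-dioxolan-4-yl]acetyl chloride (formed and consumed in the flask) | ClC(=O)C[C@@H]1OC(C)(C)OC1=O | intermediate
4 | (5S)-5-[3-(dimethyloxo-λ6-sulfanylidene)-2-oxopropyl]-2,2-dimethyl-1,3-dioxolan-4-one | CS(C)(=O)=CC(=O)C[C@@H]1OC(C)(C)OC1=O | intermediate
5 | (5S)-5-[3-chloro-3-(dimethyloxo-λ6-sulfanylidene)-2-oxopropyl]-2,2-dimethyl-1,3-dioxolan-4-one (formed and consumed in the flask) | CS(C)(=O)=C(Cl)C(=O)C[C@@H]1OC(C)(C)OC1=O | intermediate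
6 | (5S)-5-(3,3-dichloro-2-oxopropyl)-2,2-dimethyl-1,3-dioxolan-4-one | ClC(Cl)C(=O)C[C@@H]1OC(C)(C)OC1=O | intermediate
7 | propargyl bromide, 3-bromoprop-1-yne | C#CCBr | starting material
8 | allenylzinc bromide, bromo(propa-1,2-dien-1-yl)zinc (formed and consumed in the flask) | C=C=C[Zn]Br | intermediate
9 | (5S)-5-[(2S)-2-(dichloromethyl)-2-hydroxypent-4-yn-1-yl]-2,2-dimethyl-1,3-dioxolan-4-one (formed and consumed in the flask) | C#CC[C@@](O)(C(Cl)Cl)C[C@@H]1OC(C)(C)OC1=O | intermediate
10 | (3S,5S)-5-(dichloromethyl)-3-hydroxy-5-(prop-2-yn-1-yl)oxolan-2-one | C#CC[C@@]1(C(Cl)Cl)C[C@H](O)C(=O)O1 | intermediate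
11 | methyl propiolate, methyl prop-2-ynoate | C#CC(=O)OC | starting material
12 | methyl 3-bromoprop-2-ynoate | BrC#CC(=O)OC | intermediate
13 | methyl 6-[(2S,4S)-2-(dichloromethyl)-4-hydroxy-5-oxooxolan-2-yl]hexa-2,4-diynoate | COC(=O)C#CC#CC[C@@]1(C(Cl)Cl)C[C@H](O)C(=O)O1 | intermediate
14 | methyl (2E)-3-methoxybut-2-enoate | CO/C(C)=C/C(=O)OC | starting material
15 | (1Z)-1,3-dimethoxy-1-(trimethylsilyloxy)buta-1,3-diene | C=C(OC)/C=C(/OC)O[Si](C)(C)C | intermediate
16 | methyl 6-[(2S,4S)-2-(dichloromethyl)-5-oxo-4-(trimethylsilyloxy)oxolan-2-yl]hexa-2,4-diynoate (formed and consumed in the flask) | COC(=O)C#CC#CC[C@@]1(C(Cl)Cl)C[C@H](O[Si](C)(C)C)C(=O)O1 | intermediate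
17 | methyl 2-{3-[(2S,4S)-2-(dichloromethyl)-5-oxo-4-(trimethylsilyloxy)oxolan-2-yl]prop-1-yn-1-yl}-4,6-dimethoxy-6-(trimethylsilyloxy)cyclohexa-1,4-diene-1-carboxylate, acetal carbon unassigned (formed and consumed in the flask) | COC(=O)C1=C(C#CC[C@@]2(C(Cl)Cl)C[C@H](O[Si](C)(C)C)C(=O)O2)CC(OC)=CC1(OC)O[Si](C)(C)C | intermediate
18 | methyl 2-{3-[(2S,4S)-2-(dichloromethyl)-5-oxo-4-(trimethylsilyloxy)oxolan-2-yl]prop-1-yn-1-yl}-4-methoxy-6-(trimethylsilyloxy)benzoate (formed and consumed in the flask) | COC(=O)c1c(O[Si](C)(C)C)cc(OC)cc1C#CC[C@@]1(C(Cl)Cl)C[C@H](O[Si](C)(C)C)C(=O)O1 | intermediate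
19 | methyl 2-{3-[(2S,4S)-2-(dichloromethyl)-4-hydroxy-5-oxooxolan-2-yl]prop-1-yn-1-yl}-6-hydroxy-4-methoxybenzoate | COC(=O)c1c(O)cc(OC)cc1C#CC[C@@]1(C(Cl)Cl)C[C@H](O)C(=O)O1 | intermediate
20 | (3S,5R)-5-(dichloromethyl)-3-hydroxy-5-[(8-hydroxy-6-methoxy-1-oxo-1H-isochromen-3-yl)methyl]oxolan-2-one | COc1cc(O)c2c(=O)oc(C[C@@]3(C(Cl)Cl)C[C@H](O)C(=O)O3)cc2c1 | target

## Step count and least certain steps

Total step count: 9. Longest linear sequence: 7 steps (steps 1, 2, 3, 4, 6, 8, 9); steps 5 and 7 are single-step side branches.

Step 8 (key step). Three things are most likely to go wrong.
- Loss of site selectivity: cycloaddition or stepwise conjugate addition at the distal triple bond, since a 2,4-diynoate is also electrophilic at C5.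
- Thermal oligomerization of the diynoate before the diene has reacted.
- Aromatization by loss of trimethylsilanol instead of methanol, which would leave C8 methylated.

Fallback, setting out from 10 and rejoining at 19: the arene is bought instead of built. Commercial methyl 2,4,6-trihydroxybenzoate F1 would be methylated at the one hydroxyl not hydrogen-bonded to the ester (MeI, K2CO3, acetone) to methyl 2,6-dihydroxy-4-methoxybenzoate F2. One equivalent of triflic anhydride with pyridine would convert F2 into methyl 2-hydroxy-4-methoxy-6-(trifluoromethylsulfonyloxy)benzoate F3. A Sonogashira coupling of F3 with 10 (PdCl2(PPh3)2, CuI, Et3N, DMF, 50 °C) would then give 19, and steps 5 to 7 would fall away.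

Step 4. The main risk is poor facial selectivity at the ketone, because the controlling centre is 1,3 to the carbonyl and the zinc reagent is small, so a large share of material may end as the unwanted C5 epimer. Lesser risks are reductive dechlorination by residual zinc and SE2 addition giving the allenyl carbinol. Fallback, setting out from 6 and rejoining at 10: substrate control is replaced by reagent control. Allenylboronic acid pinacol ester would be added to 6 under a chiral 3,3'-disubstituted BINOL catalyst (catalytic asymmetric propargylation of ketones), using the catalyst antipode that reinforces the needed face. Work-up of the boron alkoxide gives 9, which lactonizes to 10 as in the route; no new isolable compound arises.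

Step 6. Likely failures are consumption of the electrophilic bromoynoate by conjugate addition of the amine, homocoupling of either alkyne, and base-induced isomerization of the skipped diyne to an allene. Fallback, setting out from 10 and rejoining at 13: the ester is introduced at the alcohol oxidation level.
- 10 would be coupled under the same Pd/Cu conditions with 3-bromoprop-2-yn-1-ol F4 (from propargyl alcohol, NBS and AgNO3), a non-electrophilic partner, to give (3S,5S)-5-(dichloromethyl)-3-hydroxy-5-(6-hydroxyhexa-2,4-diyn-1-yl)oxolan-2-one F5.
- The primary alcohol of F5 would be oxidized selectively with TEMPO and PhI(OAc)2 in MeCN–water to 6-[(2S,4S)-2-(dichloromethyl)-4-hydroxy-5-oxooxolan-2-yl]hexa-2,4-diynoic acid F6.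
- F6 would be esterified with MeI and KHCO3 in DMF to 13.

Step 3. Likely failures are over-chlorination through a second electrophilic chlorination before chloride displaces dimethyl sulfoxide, incomplete displacement leaving the chlorinated sulfoxonium salt, and acid-induced loss of the acetonide. Fallback, setting out from 2 and rejoining at 6: the classical β-keto ester route.
- 2 would be activated with carbonyldiimidazole and condensed with Mg(O2CCH2CO2t-Bu)2 to tert-butyl 4-[(4S)-2,2-dimethyl-5-oxo-1,3-dioxolan-4-yl]-3-oxobutanoate F7.
- SO2Cl2 (2 equiv, CH2Cl2) would chlorinate the active methylene twice to tert-butyl 2,2-dichloro-4-[(4S)-2,2-dimethyl-5-oxo-1,3-dioxolan-4-yl]-3-oxobutanoate F8.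
- Anhydrous CF3CO2H with gentle warming would remove the tert-butyl group and the dichloro keto acid would decarboxylate to 6.

Step 9. Likely failures are closure in the 5-exo-dig mode to an alkylidene phthalide, favoured if the inductively withdrawing ring C disfavours attack at the remote alkyne carbon, and simple hydration of the alkyne without ring closure. Fallback, setting out from 19 and rejoining at 20: iodonium-triggered cyclization with I2 (CH2Cl2, rt), which is dependably 6-endo for alkyl-substituted alkynes and expels the ester methyl as iodomethane, would give (3S,5R)-5-(dichloromethyl)-3-hydroxy-5-[(8-hydroxy-4-iodo-6-methoxy-1-oxo-1H-isochromen-3-yl)methyl]oxolan-2-one F9. Hydrodeiodination with Pd(OAc)2, PPh3 and HCO2H–Et3N in DMF would then give 20 and would also clear any iodine introduced on the activated arene.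

## Further compounds

F1 | step 8 | methyl 2,4,6-trihydroxybenzoate | COC(=O)c1c(O)cc(O)cc1O
F2 | step 8 | methyl 2,6-dihydroxy-4-methoxybenzoate | COC(=O)c1c(O)cc(OC)cc1O
F3 | step 8 | methyl 2-hydroxy-4-methoxy-6-(trifluoromethylsulfonyloxy)benzoate | COC(=O)c1c(O)cc(OC)cc1OS(=O)(=O)C(F)(F)F
F0 | step 4 | none | none
F4 | step 6 | 3-bromoprop-2-yn-1-ol | OCC#CBr
F5 | step 6 | (3S,5S)-5-(dichloromethyl)-3-hydroxy-5-(6-hydroxyhexa-2,4-diyn-1-yl)oxolan-2-one | OCC#CC#CC[C@@]1(C(Cl)Cl)C[C@H](O)C(=O)O1
F6 | step 6 | 6-[(2S,4S)-2-(dichloromethyl)-4-hydroxy-5-oxooxolan-2-yl]hexa-2,4-diynoic acid | OC(=O)C#CC#CC[C@@]1(C(Cl)Cl)C[C@H](O)C(=O)O1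
F7 | step 3 | tert-butyl 4-[(4S)-2,2-dimethyl-5-oxo-1,3-dioxolan-4-yl]-3-oxobutanoate | CC(C)(C)OC(=O)CC(=O)C[C@@H]1OC(C)(C)OC1=O
F8 | step 3 | tert-butyl 2,2-dichloro-4-[(4S)-2,2-dimethyl-5-oxo-1,3-dioxolan-4-yl]-3-oxobutanoate | CC(C)(C)OC(=O)C(Cl)(Cl)C(=O)C[C@@H]1OC(C)(C)OC1=O
F9 | step 9 | (3S,5R)-5-(dichloromethyl)-3-hydroxy-5-[(8-hydroxy-4-iodo-6-methoxy-1-oxo-1H-isochromen-3-yl)methyl]oxolan-2-one | COc1cc(O)c2c(=O)oc(C[C@@]3(C(Cl)Cl)C[C@H](O)C(=O)O3)c(I)c2c1
A1 | alternative 1 | 4,6-dimethoxybenzocyclobuten-1(2H)-one dimethyl acetal | COc1cc(OC)c2c(c1)CC2(OC)OC
A2 | alternative 1 | 2-iodo-3,5-dimethoxyphenyl trifluoromethanesulfonate | COc1cc(OC)c(I)c(OS(=O)(=O)C(F)(F)F)c1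
A3 | alternative 1 | 1,1-dimethoxyethene | C=C(OC)OC
A4 | alternative 1 | 4,6-dimethoxybenzocyclobuten-1(2H)-one | COc1cc(OC)c2c(c1)CC2=O
A5 | alternative 2 | (3S,5S)-5-(dichloromethyl)-3-hydroxy-5-[3-(trimethylsilyl)prop-2-yn-1-yl]oxolan-2-one | C[Si](C)(C)C#CC[C@@]1(C(Cl)Cl)C[C@H](O)C(=O)O1
A6 | alternative 2 | (2S)-4-(chloromethylidene)-2-hydroxy-7-(trimethylsilyl)hept-6-ynoic acid, alkene geometry immaterial | C[Si](C)(C)C#CCC(=CCl)C[C@H](O)C(=O)O
A7 | alternative 3 | (3S,5R)-3-(tert-butyldimethylsilyloxy)-5-(dichloromethyl)-5-[(6,8-dimethoxy-1-oxo-1H-isochromen-3-yl)methyl]oxolan-2-one | COc1cc(OC)c2c(=O)oc(C[C@@]3(C(Cl)Cl)C[C@H](O[Si](C)(C)C(C)(C)C)C(=O)O3)cc2c1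
A8 | alternative 3 | (2-carboxy-3,5-dimethoxybenzyl)triphenylphosphonium bromide | COc1cc(OC)c(C(=O)O)c(C[P+](c2ccccc2)(c2ccccc2)c2ccccc2)c1.[Br-]
A9 | alternative 3 | 2-[(2R,4S)-4-(tert-butyldimethylsilyloxy)-2-(dichloromethyl)-5-oxooxolan-2-yl]acetyl chloride | ClC(=O)C[C@@]1(C(Cl)Cl)C[C@H](O[Si](C)(C)C(C)(C)C)C(=O)O1
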